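**Strategy.** The flavanone is disconnected at C2–C3 and C4–C4a, which reveals the diazomethyl ketone of an O-aryl 4-methoxymandelic acid. The key step exploits that C3–C4 of ring C is a ketene-type CH2–C=O unit lying between the stereogenic benzylic ether carbon C2 and C4a, the only unsubstituted and most nucleophilic position of ring A. A photochemical Wolff rearrangement moves C2, with retention, from the carbonyl carbon to the diazo carbon (C2–C3). The resulting ketene, on acid catalysis, acylates C4a (C4–C4a) and closes ring C. The precursor is an open-chain (R)-α-aryloxy diazoketone made from (S)-4-methoxymandelic acid by Mitsunobu inversion with 2,3,4,5-tetramethoxyphenol.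

Key step: step 6

Assumption: 1,2,3,4-tetramethoxybenzene and (S)-4-methoxymandelic acid are taken as commercial, and the Wolff 1,2-shift is taken to proceed with retention at the migrating carbon, as in Arndt–Eistert homologations.

**Step 1**
Reactants: 1 1,2,3,4-tetramethoxybenzene
Product: 4 2,3,4,5-tetramethoxyphenol, via aryllithium 2 (not isolated), via lithium aryltrimethoxyborate 3 (not isolated)
Conditions: n-BuLi, TMEDA, THF, 0 °C; B(OMe)3, −78 °C → rt; AcOH, 30% aq. H2O2, 0 °C → rt
Reagents that add atoms: hydrogen peroxide OO (phenol oxygen); n-butyllithium [Li]CCCC and trimethyl borate COB(OC)OC (atoms carried only by 2 and 3)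
Why: Methoxy-directed ortho-lithiation can only occur at the two equivalent free positions of 1, and borylation followed by oxidative 1,2-aryl shift from boron to oxygen should convert the C–Li bond into C–OH (directed ortho-metalation/borylation/oxidation).

**Step 2**
Reactants: 5 (S)-4-methoxymandelic acid
Product: 6 allyl (2S)-2-hydroxy-2-(4-methoxyphenyl)acetate
Conditions: allyl bromide, KHCO3, DMF, rt
Reagents that add atoms: allyl bromide C=CCBr
Why: SN2 O-alkylation of the carboxylate under hydrogencarbonate conditions should leave the secondary benzylic hydroxyl and the stereocentre untouched.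

**Step 3**
Reactants: 6 allyl (2S)-2-hydroxy-2-(4-methoxyphenyl)acetate; 4 2,3,4,5-tetramethoxyphenol
Product: 7 allyl (2R)-2-(4-methoxyphenyl)-2-(2,3,4,5-tetramethoxyphenoxy)acetate
Conditions: PPh3, DIAD, toluene, 0 °C → rt
Reagents that add atoms: none
Why: In this Mitsunobu reaction phenol 4 should displace the alkoxyphosphonium of the α-hydroxy ester by an SN2 process accelerated by the adjacent ester carbonyl, so the S alcohol is inverted to the R aryl ether.

**Step 4**
Reactants: 7 allyl (2R)-2-(4-methoxyphenyl)-2-(2,3,4,5-tetramethoxyphenoxy)acetate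
Product: 8 (2R)-2-(4-methoxyphenyl)-2-(2,3,4,5-tetramethoxyphenoxy)acetic acid
Conditions: Pd(PPh3)4 (5 mol%), morpholine, THF, rt; aq. citric acid work-up
Reagents that add atoms: none
Why: Tsuji–Trost deallylation by zerovalent palladium, with morpholine as allyl acceptor, should free the acid under near-neutral conditions that do not enolise the α-aryl-α-aryloxy stereocentre.

**Step 5**
Reactants: 8 (2R)-2-(4-methoxyphenyl)-2-(2,3,4,5-tetramethoxyphenoxy)acetic acid
Product: 10 (3R)-1-diazo-3-(4-methoxyphenyl)-3-(2,3,4,5-tetramethoxyphenoxy)propan-2-one, via mixed carbonic anhydride 9 (not isolated)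
Conditions: i-BuOCOCl, N-methylmorpholine, THF, −20 °C; CH2N2 (Et2O), −20 → 0 °C
Reagents that add atoms: diazomethane C=[N+]=[N-]; isobutyl chloroformate CC(C)COC(=O)Cl (atoms carried only by 9)
Why: Mixed-anhydride activation at low temperature with a weak amine, followed by C-acylation of diazomethane (first stage of the Arndt–Eistert sequence, as used for racemisation-prone arylglycines), should give the diazomethyl ketone without touching the C–H of the stereocentre.

**Step 6**
Reactants: 10 (3R)-1-diazo-3-(4-methoxyphenyl)-3-(2,3,4,5-tetramethoxyphenoxy)propan-2-one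
Product: 12 (2S)-5,6,7,8,4'-pentamethoxyflavanone, via ketene 11 (not isolated)
Conditions: hν (365 nm), CH2Cl2 (0.01 M), −78 °C; then TfOH (10 mol%), −78 °C; aq. NaHCO3 quench
Reagents that add atoms: none
Why: Direct excitation of the s-Z diazoketone expels N2 with a concerted 1,2-shift of the stereogenic carbon from the carbonyl carbon (the future C4) to the diazo carbon (the future C3), which forms C2–C3 and ketene 11; catalytic TfOH, added only after N2 loss, then protonates 11 at C3 to an acylium ion (acyl triflate) that acylates C4a, forms C4–C4a and returns the proton. The closest known reactions are the Wolff step of the Arndt–Eistert homologation of α-amino and α-alkoxy acids and the acid-catalysed Friedel–Crafts acylation of arenes by ketenes, as in cyclisations of 3-aryloxypropanoic acid derivatives to chroman-4-ones. Ring C closes in a 6-exo-dig mode by attack of C4a on the digonal acylium carbon. No stereocentre is created: C2, set in step 3, migrates with retention, and its descriptor changes from R to S only because C3 ranks below the anisyl carbon whereas the carbonyl carbon ranked above it. The step needs Wolff rearrangement over carbene chemistry, secured by photolysis without metal or acid, and acylation of ring A over ring B, secured because C4a is the only free position of ring A, lies ortho to the O1-bearing C8a and to the C5 methoxy carbon and para to the C7 methoxy carbon and closes a six-membered ring, whereas ring B could only close an indanone at a carbon meta to its methoxy group. Low temperature, catalytic acid and a prompt basic quench should keep the C2–O1 bond from ionising, so the configuration set in step 3 should be retained.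

**Compound list**
1 | 1,2,3,4-tetramethoxybenzene | COc1ccc(OC)c(OC)c1OC | starting material
2 | (2,3,4,5-tetramethoxyphenyl)lithium | [Li]c1cc(OC)c(OC)c(OC)c1OC | intermediate
3 | lithium trimethoxy(2,3,4,5-tetramethoxyphenyl)borate | [Li+].CO[B-](OC)(OC)c1cc(OC)c(OC)c(OC)c1OC | intermediate
4 | 2,3,4,5-tetramethoxyphenol | COc1cc(O)c(OC)c(OC)c1OC | intermediate
5 | (S)-4-methoxymandelic acid, (2S)-2-hydroxy-2-(4-methoxyphenyl)acetic acid | COc1ccc([C@H](O)C(=O)O)cc1 | starting material
6 | allyl (2S)-2-hydroxy-2-(4-methoxyphenyl)acetate | COc1ccc([C@H](O)C(=O)OCC=C)cc1 | intermediate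
7 | allyl (2R)-2-(4-methoxyphenyl)-2-(2,3,4,5-tetramethoxyphenoxy)acetate | COc1ccc([C@@H](Oc2cc(OC)c(OC)c(OC)c2OC)C(=O)OCC=C)cc1 | intermediate
8 | (2R)-2-(4-methoxyphenyl)-2-(2,3,4,5-tetramethoxyphenoxy)acetic acid | COc1ccc([C@@H](Oc2cc(OC)c(OC)c(OC)c2OC)C(=O)O)cc1 | intermediate
9 | isobutyl carbonic (2R)-2-(4-methoxyphenyl)-2-(2,3,4,5-tetramethoxyphenoxy)acetic anhydride | COc1ccc([C@@H](Oc2cc(OC)c(OC)c(OC)c2OC)C(=O)OC(=O)OCC(C)C)cc1 | intermediate
10 | (3R)-1-diazo-3-(4-methoxyphenyl)-3-(2,3,4,5-tetramethoxyphenoxy)propan-2-one | COc1ccc([C@@H](Oc2cc(OC)c(OC)c(OC)c2OC)C(=O)C=[N+]=[N-])cc1 | intermediate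
11 | (3S)-3-(4-methoxyphenyl)-3-(2,3,4,5-tetramethoxyphenoxy)prop-1-en-1-one (ketene) | COc1ccc([C@@H](Oc2cc(OC)c(OC)c(OC)c2OC)C=C=O)cc1 | intermediate
12 | (2S)-5,6,7,8,4'-pentamethoxyflavanone | COc1ccc([C@@H]2CC(=O)c3c(OC)c(OC)c(OC)c(OC)c3O2)cc1 | target

**Total step count:** 6
**Longest linear sequence:** 5 steps (5 → 6 → 7 → 8 → 10 → 12; the branch 1 → 4 joins at step 3 and is equally long).

**Steps most likely to fail**

1. Step 6 (key step). The ketene may dimerise or be intercepted by adventitious nucleophiles before it acylates ring A. Photolysis may leak into carbene pathways such as attack of the carbene carbon on ring A. The acid may ionise the C2–O1 bond and erode the enantiomeric purity. The fallback sets out from 10 and comes back at 12 by splitting the cascade into two known operations. Irradiation of 10 (365 nm) in THF/H2O should trap ketene 11 with water as (3S)-3-(4-methoxyphenyl)-3-(2,3,4,5-tetramethoxyphenoxy)propanoic acid F1 (Arndt–Eistert homologation). Treatment of F1 with trifluoroacetic anhydride in CH2Cl2 at 0 °C should give the mixed trifluoroacetic anhydride F2, which should cyclise at C4a by intramolecular Friedel–Crafts acylation to 12.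

2. Step 3. Partial ionisation of the 4-methoxybenzylic alkoxyphosphonium (SN1 leakage) or enolisation of the product ester under the basic Mitsunobu medium would lower the enantiomeric purity, and the ortho-methoxy group may slow the substitution. The fallback sets out from 4 and comes back at 8 by catalytic asymmetric carbenoid O–H insertion. Commercial methyl 4-methoxyphenylacetate is converted by diazo transfer (4-acetamidobenzenesulfonyl azide, DBU, MeCN) into methyl 2-diazo-2-(4-methoxyphenyl)acetate F3. Insertion of F3 into the O–H bond of 4 with PdCl2(PhCN)2 (divalent palladium), a chiral spiro-bisoxazoline ligand of the enantiomeric series that delivers the R ester, and NaB[3,5-(CF3)2C6H3]4 in CHCl3 should give methyl (2R)-2-(4-methoxyphenyl)-2-(2,3,4,5-tetramethoxyphenoxy)acetate F4. Hydrolysis of F4 with Me3SnOH in 1,2-dichloroethane at 70 °C, with dilute HCl work-up, should give 8 without epimerisation.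

3. Step 5. The activated α-aryl-α-aryloxy acid may enolise or form a ketene (racemisation), and diazomethane may attack the carbonate carbonyl of 9 (methyl ester formation). The fallback sets out from 4 and comes back at 12, and avoids acyl activation next to a stereocentre. Acetylation of 4 at its only free ring position (Ac2O, catalytic Sc(OTf)3, MeNO2, 50 °C; acylation/Fries) should give 1-(2-hydroxy-3,4,5,6-tetramethoxyphenyl)ethan-1-one F5. Condensation with N,N-dimethylformamide dimethyl acetal should give the enaminone (E)-3-(dimethylamino)-1-(2-hydroxy-3,4,5,6-tetramethoxyphenyl)prop-2-en-1-one F6, which should close with HCl in CH2Cl2 to 5,6,7,8-tetramethoxy-4H-chromen-4-one F7. Enantioselective conjugate addition of 4-methoxyphenylboronic acid to F7, catalysed by Pd(OCOCF3)2 (divalent palladium) with the enantiomer of the tert-butyl pyridine-oxazoline ligand that delivers the 2S product (NH4PF6, H2O, 1,2-dichloroethane, 60 °C), should give 12.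

**Further compounds**
F1 | step 6 | (3S)-3-(4-methoxyphenyl)-3-(2,3,4,5-tetramethoxyphenoxy)propanoic acid | COc1ccc([C@@H](Oc2cc(OC)c(OC)c(OC)c2OC)CC(=O)O)cc1
F2 | step 6 | (3S)-3-(4-methoxyphenyl)-3-(2,3,4,5-tetramethoxyphenoxy)propanoic trifluoroacetic anhydride | COc1ccc([C@@H](Oc2cc(OC)c(OC)c(OC)c2OC)CC(=O)OC(=O)C(F)(F)F)cc1
F3 | step 3 | methyl 2-diazo-2-(4-methoxyphenyl)acetate | COC(=O)C(=[N+]=[N-])c1ccc(OC)cc1
F4 | step 3 | methyl (2R)-2-(4-methoxyphenyl)-2-(2,3,4,5-tetramethoxyphenoxy)acetate | COc1ccc([C@@H](Oc2cc(OC)c(OC)c(OC)c2OC)C(=O)OC)cc1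
F5 | step 5 | 1-(2-hydroxy-3,4,5,6-tetramethoxyphenyl)ethan-1-one | CC(=O)c1c(O)c(OC)c(OC)c(OC)c1OC
F6 | step 5 | (E)-3-(dimethylamino)-1-(2-hydroxy-3,4,5,6-tetramethoxyphenyl)prop-2-en-1-one | CN(C)/C=C/C(=O)c1c(O)c(OC)c(OC)c(OC)c1OC
F7 | step 5 | 5,6,7,8-tetramethoxy-4H-chromen-4-one | O=c1ccoc2c1c(OC)c(OC)c(OC)c2OC
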